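**Plan**

- Retrosynthetic cuts, last-made first: the C‑methyl of ring A (back to a ring C–H), the O‑methyl of ring A (back to OH), then in each quinone ring the two bonds that flank one O=C–C(O) pair. In ring A these are the bond from the quinone carbonyl carbon to the chain‑bearing carbon and the bond from the methoxy‑bearing carbon to the neighbouring carbon that ends up carrying the methyl group.
- Enabling feature: each ring is the enol form of a cyclohexane‑1,2,4,5‑tetraone, i.e. an oxalyl C2 unit set between the two α‑carbons of a vicinal diketone (ring A: CH3–CO–CO–CH2–chain; ring B: CH3CH2–CO–CO–CH2–chain). A double Claisen condensation with diethyl oxalate therefore gives the hydroxyquinone directly at its final oxidation level.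
- Forward order: ω‑pentadecalactone is opened to a C15 chain with two different ends and capped with a propynyl and a butynyl unit (steps 1–5); both alkynes are oxidised to 1,2‑diketones (step 6); ring A and ring B then arise together in step 7.
- Ring A is made without its C‑methyl on purpose: its single ring C–H directs the acid‑catalysed O‑methylation to the neighbouring enolic OH (step 8) and is then filled by a methyl radical (step 9). Ring B has no C–H and stays untouched.
- Stereochemistry: the target has no stereocentre and no stereogenic double bond, so nothing has to be set.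

Key step: step 7

Remark: the 2,5‑dihydroxyquinone rings are written in the tautomer of the target SMILES (the two para‑quinone tautomers of each ring interconvert freely); 1‑propynyllithium and 1‑butyne are taken as purchased.

**Route**

Step 1
Reactants: 1 ω‑pentadecalactone (oxacyclohexadecan‑2‑one)
Product: 2 15‑bromopentadecanoic acid
Conditions: HBr (33% in AcOH), conc. H2SO4 (cat.), 70 °C
Reagents that add atoms: hydrogen bromide, Br
Why: Acid‑mediated ring opening of a macrolactone (SN2 attack of bromide on the protonated alkyl–oxygen carbon) is the standard route to ω‑bromo acids and gives a C15 chain whose two ends differ from the outset.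

Step 2
Reactants: 2 15‑bromopentadecanoic acid; 3 1‑propynyllithium
Product: 4 octadec‑16‑ynoic acid
Conditions: 3 (2.5 equiv), THF/DMPU, −20 °C to rt; then 1 M HCl
Reagents that add atoms: none
Why: Acetylide alkylation (SN2) of the primary bromide in a dipolar co‑solvent should proceed on the lithium carboxylate, which is formed by the first equivalent of 3 and is not attacked by the acetylide.

Step 3
Reactants: 4 octadec‑16‑ynoic acid
Product: 5 octadec‑16‑yn‑1‑ol
Conditions: LiAlH4, THF, 0 °C to rt; aqueous NaOH work‑up
Reagents that add atoms: none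
Why: LiAlH4 reduction of a carboxylic acid to the primary alcohol; the isolated internal alkyne is inert to the hydride under these conditions.

Step 4
Reactants: 5 octadec‑16‑yn‑1‑ol
Product: 6 18‑bromooctadec‑2‑yne
Conditions: CBr4, PPh3, CH2Cl2, 0 °C to rt
Reagents that add atoms: tetrabromomethane, BrC(Br)(Br)Br
Why: Appel reaction: the alkoxyphosphonium ion is displaced by bromide at the primary carbon under neutral conditions that leave the alkyne untouched.

Step 5
Reactants: 6 18‑bromooctadec‑2‑yne; 7 1‑butyne
Product: 9 docosa‑2,19‑diyne, via 1‑butynyllithium 8 (not isolated)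
Conditions: 7, n‑BuLi, THF, −78 °C; then 6, DMPU, −78 °C to rt
Reagents that add atoms: none
Why: A second acetylide alkylation (SN2) of a primary bromide, by the lithium acetylide 8 made from 7, installs the ethyl‑capped alkyne that will become ring B.

Step 6
Reactants: 9 docosa‑2,19‑diyne
Product: 10 docosane‑2,3,19,20‑tetraone
Conditions: RuCl3·xH2O (cat.), NaIO4, NaHCO3, MgSO4, EtOAc/MeCN/H2O, 0 °C to rt, short contact time
Reagents that add atoms: sodium periodate, [Na+].[O-]I(=O)(=O)=O
Why: RuO4‑catalysed oxidation of internal dialkyl alkynes (RuCl3/NaIO4) is a known route to 1,2‑diketones, and buffering with a short contact time should hold back cleavage of the diketones to acids.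

Step 7
Reactants: 10 docosane‑2,3,19,20‑tetraone; 11 diethyl oxalate
Product: 13 bis‑quinone 1‑(2,5‑dihydroxy‑3,6‑dioxocyclohexa‑1,4‑dien‑1‑yl)‑13‑(2,5‑dihydroxy‑4‑methyl‑3,6‑dioxocyclohexa‑1,4‑dien‑1‑yl)tridecane, via open‑chain bis‑oxalyl adduct 12 (not isolated)
Conditions: 11 (3 equiv), NaOEt (10 equiv), EtOH/THF, slow addition of 10 at 0 °C, then 65 °C, N2; 2 M HCl
Reagents that add atoms: none
Why: Proposed new method: under ethoxide each vicinal diketone of 10 is enolised, one α‑carbon is C‑acylated by diethyl oxalate (crossed Claisen condensation, adduct 12) and the second α‑carbon then attacks the remaining ester carbonyl of the same oxalyl unit (Dieckmann condensation), so in ring A the oxalyl carbons become bonded to the chain‑bearing carbon and to the former CH3 carbon, and the resulting cyclohexane‑1,2,4,5‑tetraone is, as its enol, the 2,5‑dihydroxy‑1,4‑benzoquinone with no oxidant needed. The closest known reaction types are the double Claisen condensation of dialkyl ketones with diethyl oxalate to cyclopentane‑1,2,4‑triones and that of diethyl adipate with diethyl oxalate to a 2,3‑dioxocyclohexane‑1,4‑dicarboxylate, whereas an unactivated 1,2‑diketone has not been established as the four‑carbon bis‑nucleophile. Ring A and ring B each close by a 6‑exo‑trig acyl substitution. No stereocentre is formed. The selectivity needed is C‑acylation by oxalate ahead of self‑aldol condensation of the diketone and ring closure ahead of chain extension, which should be secured by adding 10 slowly to the non‑enolisable, highly electrophilic oxalate and by the irreversible formation of the sparingly soluble dihydroxyquinone dianion (a doubly vinylogous carboxylate) that drains all reversible intermediates. Regiochemistry is not an issue because the oxalyl unit is symmetric and both α‑carbons of each diketone end up acylated.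

Step 8
Reactants: 13 bis‑quinone (ring A with a free ring C–H)
Product: 14 1‑(2‑hydroxy‑5‑methoxy‑3,6‑dioxocyclohexa‑1,4‑dien‑1‑yl)‑13‑(2,5‑dihydroxy‑4‑methyl‑3,6‑dioxocyclohexa‑1,4‑dien‑1‑yl)tridecane
Conditions: MeOH/THF, conc. H2SO4 (cat.), 50 °C, stopped when 13 is consumed
Reagents that add atoms: methanol, CO
Why: Acid‑catalysed etherification of a hydroxyquinone (vinylogous Fischer esterification) proceeds by addition of methanol to the protonated enol carbon, which is feasible only where the neighbouring ring carbon carries H, so of the four enolic OH groups only the one next to the C–H of ring A should react (the behaviour known for 3‑alkyl‑2,5‑dihydroxy‑ and 3‑alkyl‑2‑hydroxyquinones) while the three alkyl‑flanked ones stay free.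

Step 9
Reactants: 14 mono‑methyl ether
Product: 15 1‑(2‑hydroxy‑5‑methoxy‑4‑methyl‑3,6‑dioxocyclohexa‑1,4‑dien‑1‑yl)‑13‑(2,5‑dihydroxy‑4‑methyl‑3,6‑dioxocyclohexa‑1,4‑dien‑1‑yl)tridecane (target)
Conditions: AcOH (10 equiv), AgNO3 (0.3 equiv), (NH4)2S2O8 (3 equiv), MeCN/H2O, 65 °C
Reagents that add atoms: acetic acid, CC(=O)O
Why: Jacobsen–Torssell decarboxylative radical alkylation (a Minisci‑type reaction): the methyl radical formed from acetic acid by silver/persulfate adds to the only quinone C–H, giving a radical stabilised by the adjacent methoxy and carbonyl groups that is oxidised back to the quinone, and ring B offers no C–H.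

**Compound list**

1 | ω‑pentadecalactone (oxacyclohexadecan‑2‑one) | O=C1CCCCCCCCCCCCCCO1 | starting material
2 | 15‑bromopentadecanoic acid | OC(=O)CCCCCCCCCCCCCCBr | intermediate
3 | 1‑propynyllithium | [Li]C#CC | starting material
4 | octadec‑16‑ynoic acid | CC#CCCCCCCCCCCCCCCC(=O)O | intermediate
5 | octadec‑16‑yn‑1‑ol | CC#CCCCCCCCCCCCCCCCO | intermediate
6 | 18‑bromooctadec‑2‑yne | CC#CCCCCCCCCCCCCCCCBr | intermediate
7 | 1‑butyne | CCC#C | starting material
8 | 1‑butynyllithium | [Li]C#CCC | intermediate (not isolated)
9 | docosa‑2,19‑diyne | CC#CCCCCCCCCCCCCCCCC#CCC | intermediate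
10 | docosane‑2,3,19,20‑tetraone | CC(=O)C(=O)CCCCCCCCCCCCCCCC(=O)C(=O)CC | intermediate
11 | diethyl oxalate | CCOC(=O)C(=O)OCC | starting material
12 | diethyl 3‑methyl‑2,4,5,21,22,24‑hexaoxopentacosanedioate (open‑chain bis‑oxalyl adduct, drawn in the keto form) | CCOC(=O)C(=O)C(C)C(=O)C(=O)CCCCCCCCCCCCCCCC(=O)C(=O)CC(=O)C(=O)OCC | intermediate (not isolated)
13 | 1‑(2,5‑dihydroxy‑3,6‑dioxocyclohexa‑1,4‑dien‑1‑yl)‑13‑(2,5‑dihydroxy‑4‑methyl‑3,6‑dioxocyclohexa‑1,4‑dien‑1‑yl)tridecane | OC1=CC(=O)C(O)=C(CCCCCCCCCCCCCC2=C(O)C(=O)C(C)=C(O)C2=O)C1=O | intermediate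
14 | 1‑(2‑hydroxy‑5‑methoxy‑3,6‑dioxocyclohexa‑1,4‑dien‑1‑yl)‑13‑(2,5‑dihydroxy‑4‑methyl‑3,6‑dioxocyclohexa‑1,4‑dien‑1‑yl)tridecane | COC1=CC(=O)C(O)=C(CCCCCCCCCCCCCC2=C(O)C(=O)C(C)=C(O)C2=O)C1=O | intermediate
15 | 1‑(2‑hydroxy‑5‑methoxy‑4‑methyl‑3,6‑dioxocyclohexa‑1,4‑dien‑1‑yl)‑13‑(2,5‑dihydroxy‑4‑methyl‑3,6‑dioxocyclohexa‑1,4‑dien‑1‑yl)tridecane | COC1=C(C)C(=O)C(O)=C(CCCCCCCCCCCCCC2=C(O)C(=O)C(C)=C(O)C2=O)C1=O | target

**Step count and risks**

Total step count: 9. Longest linear sequence: 9 steps (1 to 15).

Steps most likely to fail:

1. Step 7 (Proposed new method). Self‑aldol condensation and oligomerisation of the diketone enolates may outrun C‑acylation, or the sequence may stop at the open‑chain stage before ring closure. The fallback uses known chemistry only, sets out from 1 and comes back to the route at 15. Saponification of 1 (NaOH) and oxidation of the ω‑hydroxy acid (TEMPO, NaOCl, NaClO2) should give pentadecanedioic acid F1. A twofold silver/persulfate decarboxylative radical alkylation of excess purchased 2,5‑dihydroxy‑1,4‑benzoquinone (AgNO3, (NH4)2S2O8, MeCN/H2O, 65 °C) should give the symmetric 1,13‑bis(2,5‑dihydroxy‑3,6‑dioxocyclohexa‑1,4‑dien‑1‑yl)tridecane F2, in which both rings keep a C–H. Methanolysis as in step 8, stopped at partial conversion, should give the mono‑methyl ether F3 (a statistical step; unchanged F2 is recycled). The conditions of step 9 should then methylate both ring C–H positions to give 15.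

2. Step 8. Site selectivity may be lost through etherification of ring B or of the chain‑flanked OH of ring A, or through over‑methylation. The fallback sets out from 13 and comes back at 14. Exhaustive O‑methylation (dimethyl sulfate, K2CO3, acetone, reflux) should give the tetramethyl ether F4. Selective acid hydrolysis (70% HClO4, CH2Cl2/dioxane, rt) is known to cleave methoxy groups that sit next to an alkyl substituent on a 2,5‑dimethoxyquinone and to spare the one next to a ring C–H, so it should remove the three alkyl‑flanked methyl groups and leave 14.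

3. Step 9. The methyl radical may add sluggishly, abstract hydrogen from the chain, or the free hydroxyquinones may be degraded by the oxidising silver/persulfate medium. The fallback sets out from 14 and comes back at 15. Electrophilic bromination of the single ring C–H (Br2, NaOAc, AcOH, rt) should give the bromoquinone F5. Stille methylation (SnMe4, Pd(PPh3)4, dioxane, 90 °C) should then replace bromine by methyl to give 15.

**Further compounds**

F1 | step 7 | pentadecanedioic acid | OC(=O)CCCCCCCCCCCCCC(=O)O
F2 | step 7 | 1,13‑bis(2,5‑dihydroxy‑3,6‑dioxocyclohexa‑1,4‑dien‑1‑yl)tridecane | OC1=CC(=O)C(O)=C(CCCCCCCCCCCCCC2=C(O)C(=O)C=C(O)C2=O)C1=O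
F3 | step 7 | 1‑(2‑hydroxy‑5‑methoxy‑3,6‑dioxocyclohexa‑1,4‑dien‑1‑yl)‑13‑(2,5‑dihydroxy‑3,6‑dioxocyclohexa‑1,4‑dien‑1‑yl)tridecane | COC1=CC(=O)C(O)=C(CCCCCCCCCCCCCC2=C(O)C(=O)C=C(O)C2=O)C1=O
F4 | step 8 | 1‑(2,5‑dimethoxy‑3,6‑dioxocyclohexa‑1,4‑dien‑1‑yl)‑13‑(2,5‑dimethoxy‑4‑methyl‑3,6‑dioxocyclohexa‑1,4‑dien‑1‑yl)tridecane | COC1=CC(=O)C(OC)=C(CCCCCCCCCCCCCC2=C(OC)C(=O)C(C)=C(OC)C2=O)C1=O
F5 | step 9 | 1‑(4‑bromo‑2‑hydroxy‑5‑methoxy‑3,6‑dioxocyclohexa‑1,4‑dien‑1‑yl)‑13‑(2,5‑dihydroxy‑4‑methyl‑3,6‑dioxocyclohexa‑1,4‑dien‑1‑yl)tridecane | COC1=C(Br)C(=O)C(O)=C(CCCCCCCCCCCCCC2=C(O)C(=O)C(C)=C(O)C2=O)C1=O
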